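**Plan**
1. Retrosynthesis: after the three phenol protecting groups are removed, the only skeletal cut is the benzylic bond between C11 (the CH2 on C9 of the decalin) and aryl C5. The C11 radical is traced back to a carboxylic acid one carbon longer, and that acid to the γ-lactone of (+)-sclareolide.
2. Enabling feature: C11 is a primary CH2 on the C9 stereocentre of ring B. In sclareolide this same CH2 is the α-carbon of the lactone carbonyl (C12, lost as CO2), and the lactone C8–O bond sits where the C7=C8 alkene is needed. On the benzoate ring, C5 is the one CH that is ortho/para to two hydroxyls and meta to the ester.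
3. Forward: lactone → Δ7 ester (acidic opening/elimination) → acid → N-acyloxyphthalimide; arene → 5-bromide → tris-silyl ether; the halves are joined by a nickel-electrocatalytic decarboxylative arylation; fluoride desilylation ends the route.
4. Stereochemistry: no ring and no stereocentre is made. Rings A and B and the stereocentres C5, C9 and C10 come from sclareolide, the C8 stereocentre is deliberately destroyed, and the radical forms at C11, next to but not at C9.

Key step: step 6

Remark: (+)-sclareolide and methyl 2,3,4-trihydroxybenzoate are taken as commercial. The target decalin has the 5α-H, 9α-H, 10β-CH3 arrangement of sclareolide, i.e. (1S,4aS,8aS). Drimane numbering is used for the decalin (C11 = CH2 on C9, C12 = methyl on C8); the arene is numbered from the ester-bearing carbon.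

**Step 1**
Reactants: 1 (+)-sclareolide
Product: 2 methyl 2-[(1S,4aS,8aS)-2,5,5,8a-tetramethyl-1,4,4a,5,6,7,8,8a-octahydronaphthalen-1-yl]acetate (Δ7 ester)
Conditions: conc. H2SO4 (2 equiv), MeOH, rt; chromatography on AgNO3-impregnated silica
Reagents that add atoms: methanol, CO
Why: Acid-mediated lactone opening by ionization of the tertiary C8–O bond with Fischer esterification of the released acid (which blocks relactonization), followed by loss of a C7 proton from the C8 cation, should favour the endocyclic trisubstituted Δ7 alkene over the exocyclic and the strained tetrasubstituted isomers, which are removed on silver-loaded silica; C5, C9 and C10 are not touched.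

**Step 2**
Reactants: 2 Δ7 methyl ester
Product: 3 2-[(1S,4aS,8aS)-2,5,5,8a-tetramethyl-1,4,4a,5,6,7,8,8a-octahydronaphthalen-1-yl]acetic acid
Conditions: LiOH·H2O, THF/MeOH/H2O, 50 °C; then 1 M HCl to pH 3, 0 °C
Reagents that add atoms: LiOH·H2O (hydroxide oxygen), [Li+].[OH-].O
Why: Saponification of an unhindered primary ester should be clean, and the brief cold acidification avoids acid-driven relactonization onto the Δ7 alkene; no stereocentre is involved.

**Step 3**
Reactants: 3 Δ7 acid
Product: 4 1,3-dioxoisoindolin-2-yl 2-[(1S,4aS,8aS)-2,5,5,8a-tetramethyl-1,4,4a,5,6,7,8,8a-octahydronaphthalen-1-yl]acetate (redox-active ester)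
Conditions: N-hydroxyphthalimide, N,N'-diisopropylcarbodiimide, DMAP (cat.), CH2Cl2, rt
Reagents that add atoms: N-hydroxyphthalimide, O=C1c2ccccc2C(=O)N1O
Why: Steglich-type carbodiimide esterification should convert the acid into the N-acyloxyphthalimide, whose N–O bond accepts one electron and so makes the carboxyl group a radical leaving group.

**Step 4**
Reactants: 5 methyl 2,3,4-trihydroxybenzoate
Product: 6 methyl 5-bromo-2,3,4-trihydroxybenzoate
Conditions: NBS (1.0 equiv), MeCN, −20 → 0 °C, dark
Reagents that add atoms: N-bromosuccinimide, O=C1CCC(=O)N1Br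
Why: Electrophilic aromatic bromination should go to C5, which is ortho to the 4-OH, para to the 2-OH and meta to the ester, whereas C6 is ortho to the ester and activated by one hydroxyl only; one equivalent at low temperature limits over-bromination and quinone formation.

**Step 5**
Reactants: 6 methyl 5-bromo-2,3,4-trihydroxybenzoate
Product: 7 methyl 5-bromo-2,3,4-tris[(tert-butyldimethylsilyl)oxy]benzoate
Conditions: TBSOTf (3.6 equiv), 2,6-lutidine (5 equiv), CH2Cl2, 0 °C → rt
Reagents that add atoms: tert-butyldimethylsilyl trifluoromethanesulfonate, CC(C)(C)[Si](C)(C)OS(=O)(=O)C(F)(F)F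
Why: Exhaustive O-silylation with the strong silyl donor should mask all three acidic phenols (which would otherwise consume charge at the cathode) with groups that are inert to reduction and can later be removed by fluoride without acid.

**Step 6**
Reactants: 4 redox-active ester of the Δ7 acid, 7 methyl 5-bromo-2,3,4-tris[(tert-butyldimethylsilyl)oxy]benzoate
Product: 8 methyl 2,3,4-tris[(tert-butyldimethylsilyl)oxy]-5-{[(1S,4aS,8aS)-2,5,5,8a-tetramethyl-1,4,4a,5,6,7,8,8a-octahydronaphthalen-1-yl]methyl}benzoate
Conditions: 4 (1.5 equiv), 7 (1.0 equiv), NiCl2·6H2O (20 mol %), 2,2'-bipyridine (20 mol %), AgNO3 (0.3 equiv), NMP, Mg anode, reticulated vitreous carbon cathode, undivided cell, constant current (about 2.5 F per mol of 7), rt, argon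
Reagents that add atoms: none
Why: Cathodic reduction gives low-valent nickel bipyridine, which inserts into the C–Br bond of 7, while one-electron reduction of the N-acyloxyphthalimide 4 (at nickel or at the silver-coated cathode) releases phthalimide anion and CO2 and leaves the primary C11 radical; the aryl nickel species in the divalent state captures this radical and the resulting trivalent aryl(alkyl)nickel reductively eliminates the C11–aryl bond, the Mg anode supplying the electrons. The closest known reaction type is the nickel-electrocatalytic decarboxylative arylation of redox-active esters with aryl halides (a cross-electrophile coupling). No ring is closed and no stereocentre is formed; C9 keeps its configuration because the radical sits one atom away from it. The step needs cross-coupling over homo-coupling, which the different activation modes of the two partners (two-electron oxidative addition for C–Br, one-electron fragmentation for the ester) should secure, with the cheaper ester in excess. It also needs the homoallylic C11 radical to stay intact: 3-exo closure onto C8 is slow and reversible, the cyclopropylcarbinyl radical reopens through its exocyclic bond back to the C11 radical, and capture by nickel should be faster. The methyl ester, the aryl silyl ethers and the trisubstituted alkene should be inert at the working potential.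

**Step 7**
Reactants: 8 tris-silyl ether of the target
Product: 9 methyl 2,3,4-trihydroxy-5-{[(1S,4aS,8aS)-2,5,5,8a-tetramethyl-1,4,4a,5,6,7,8,8a-octahydronaphthalen-1-yl]methyl}benzoate (CNP0185238.1)
Conditions: TBAF (3.3 equiv), AcOH (3.5 equiv), THF, 0 °C, argon
Reagents that add atoms: none
Why: Fluoride-mediated Si–O cleavage driven by Si–F bond formation should free all three phenols, while the acetic acid buffer keeps the pyrogallol unit from air oxidation as its phenoxide and no acid strong enough to cyclize the 4-OH onto the Δ7 alkene (chroman formation) is present.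

**Compound list**
1 | (+)-sclareolide, (3aR,5aS,9aS,9bR)-3a,6,6,9a-tetramethyldecahydronaphtho[2,1-b]furan-2(1H)-one | O=C1C[C@H]2[C@@](C)(CC[C@H]3C(C)(C)CCC[C@]23C)O1 | starting material
2 | methyl 2-[(1S,4aS,8aS)-2,5,5,8a-tetramethyl-1,4,4a,5,6,7,8,8a-octahydronaphthalen-1-yl]acetate | COC(=O)C[C@H]1C(C)=CC[C@H]2C(C)(C)CCC[C@]12C | intermediate
3 | 2-[(1S,4aS,8aS)-2,5,5,8a-tetramethyl-1,4,4a,5,6,7,8,8a-octahydronaphthalen-1-yl]acetic acid | OC(=O)C[C@H]1C(C)=CC[C@H]2C(C)(C)CCC[C@]12C | intermediate
4 | 1,3-dioxoisoindolin-2-yl 2-[(1S,4aS,8aS)-2,5,5,8a-tetramethyl-1,4,4a,5,6,7,8,8a-octahydronaphthalen-1-yl]acetate | O=C(C[C@H]1C(C)=CC[C@H]2C(C)(C)CCC[C@]12C)ON1C(=O)c2ccccc2C1=O | intermediate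
5 | methyl 2,3,4-trihydroxybenzoate | COC(=O)c1ccc(O)c(O)c1O | starting material
6 | methyl 5-bromo-2,3,4-trihydroxybenzoate | COC(=O)c1cc(Br)c(O)c(O)c1O | intermediate
7 | methyl 5-bromo-2,3,4-tris[(tert-butyldimethylsilyl)oxy]benzoate | COC(=O)c1cc(Br)c(O[Si](C)(C)C(C)(C)C)c(O[Si](C)(C)C(C)(C)C)c1O[Si](C)(C)C(C)(C)C | intermediate
8 | methyl 2,3,4-tris[(tert-butyldimethylsilyl)oxy]-5-{[(1S,4aS,8aS)-2,5,5,8a-tetramethyl-1,4,4a,5,6,7,8,8a-octahydronaphthalen-1-yl]methyl}benzoate | COC(=O)c1cc(C[C@H]2C(C)=CC[C@H]3C(C)(C)CCC[C@]23C)c(O[Si](C)(C)C(C)(C)C)c(O[Si](C)(C)C(C)(C)C)c1O[Si](C)(C)C(C)(C)C | intermediate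
9 | methyl 2,3,4-trihydroxy-5-{[(1S,4aS,8aS)-2,5,5,8a-tetramethyl-1,4,4a,5,6,7,8,8a-octahydronaphthalen-1-yl]methyl}benzoate | COC(=O)c1cc(C[C@H]2C(C)=CC[C@H]3C(C)(C)CCC[C@]23C)c(O)c(O)c1O | target

**Step count**
Total steps: 7. Longest linear sequence: 5 steps (1 → 2 → 3 → 4 → 8 → 9); the arene branch (5 → 6 → 7) has 2 steps before the union.

**Steps most likely to fail**

Step 6. Oxidative addition of the electron-rich, ortho-silyloxy aryl bromide may lag behind radical generation, so that the alkyl fragment is lost to reduction or dimerization and the arene to hydrodebromination. The fallback sets out from 4 and comes back at 8, and replaces the radical capture at nickel by a two-electron transmetallation at palladium. A decarboxylative borylation of 4 (Cu(acac)2 cat., bis(pinacolato)diboron, LiOH·H2O, MgCl2, dioxane/DMF, rt) should give 2-(drim-7-en-11-yl)-4,4,5,5-tetramethyl-1,3,2-dioxaborolane F1. A Suzuki–Miyaura coupling of this boronate with 7 (Pd(OAc)2, RuPhos, K3PO4, toluene/H2O, 80 °C) should then give 8. Any partial loss of silyl groups under the base is harmless because step 7 removes all three.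

Step 1. Proton loss from the C8 cation may be unselective (exocyclic and tetrasubstituted alkenes), methanol may capture the cation, and the lactone may re-form. The fallback sets out from 1 and comes back at 2, and separates ring opening, elimination and alkene positioning into three controlled events. Saponification (KOH, MeOH, reflux) and alkylation of the carboxylate (MeI, DMF) should give methyl 2-[(1R,2R,4aS,8aS)-2-hydroxy-2,5,5,8a-tetramethyldecahydronaphthalen-1-yl]acetate F2. Its equatorial 8α-hydroxyl has no anti-periplanar ring hydrogen, so kinetic dehydration (SOCl2, pyridine, CH2Cl2, −78 °C) should give mainly the exocyclic alkene methyl 2-[(1S,4aS,8aS)-5,5,8a-trimethyl-2-methylidenedecahydronaphthalen-1-yl]acetate F3. Catalytic HI in benzene at rt should then move the double bond into the ring towards the accessible C7 side and give 2.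

Step 5. Silylation may stop short at the crowded 2,3,4-positions, or silyl groups may migrate or be lost later. The fallback sets out from 6 and comes back at 9, and changes the protecting-group strategy from silyl to acyl. Acetylation (Ac2O, pyridine, DMAP cat., rt) should give methyl 2,3,4-triacetoxy-5-bromobenzoate F4. Coupling of F4 with 4 under the conditions of step 6 should give methyl 2,3,4-triacetoxy-5-{[(1S,4aS,8aS)-2,5,5,8a-tetramethyl-1,4,4a,5,6,7,8,8a-octahydronaphthalen-1-yl]methyl}benzoate F5. Methanolysis (K2CO3 cat., degassed MeOH, 0 °C, argon, AcOH quench) should then give 9; the methyl ester is unchanged by methanol.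

**Further compounds**
F1 | step 6 | 2-(drim-7-en-11-yl)-4,4,5,5-tetramethyl-1,3,2-dioxaborolane (C11 pinacol boronate, decalin configuration as in 4) | CC1(C)OB(C[C@H]2C(C)=CC[C@H]3C(C)(C)CCC[C@]23C)OC1(C)C
F2 | step 1 | methyl 2-[(1R,2R,4aS,8aS)-2-hydroxy-2,5,5,8a-tetramethyldecahydronaphthalen-1-yl]acetate | COC(=O)C[C@H]1[C@](C)(O)CC[C@H]2C(C)(C)CCC[C@]12C
F3 | step 1 | methyl 2-[(1S,4aS,8aS)-5,5,8a-trimethyl-2-methylidenedecahydronaphthalen-1-yl]acetate | COC(=O)C[C@H]1C(=C)CC[C@H]2C(C)(C)CCC[C@]12C
F4 | step 5 | methyl 2,3,4-triacetoxy-5-bromobenzoate | COC(=O)c1cc(Br)c(OC(C)=O)c(OC(C)=O)c1OC(C)=O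
F5 | step 5 | methyl 2,3,4-triacetoxy-5-{[(1S,4aS,8aS)-2,5,5,8a-tetramethyl-1,4,4a,5,6,7,8,8a-octahydronaphthalen-1-yl]methyl}benzoate | COC(=O)c1cc(C[C@H]2C(C)=CC[C@H]3C(C)(C)CCC[C@]23C)c(OC(C)=O)c(OC(C)=O)c1OC(C)=O
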